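The data come from a simulation on assumed constants, and the scatter is random.

Ring in theta and epsilon moves together with starting material, so before choosing between alder and maple you want two things: how that pair divides, and how much of the charge stays in it.

| flask | starting material | temperature | remark | time |
|---|---|---|---|---|
| theta | 0.32 M | 55 °C | run made earlier |  |
| epsilon | 1.1 M | 68 °C | run made earlier |  |
| alder | 0.80 M | 60 °C |  | 20 min |
| maple | 0.25 M | 75 °C |  | 6.0 min |

- theta (time / min: ring / %, starting material / %): 0.833: 29.0, 45.9; 2.00: 30.6, 40.7; 4.00: 29.8, 38.3; 6.00: 27.8, 34.6; 8.00: 25.9, 34.7; 12.0: 23.2, 31.7; 15.0: 23.5, 30.4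
- epsilon (time / min: ring / %, starting material / %): 0.833: 34.4, 35.0; 2.00: 31.5, 32.1; 4.00: 29.8, 29.2; 6.00: 27.9, 29.0; 8.00: 28.0, 28.1; 12.0: 27.0, 28.6; 15.0: 28.0, 28.4

(readings scatter by 0.5 percentage points)

- the winner by amount of ring, in percent of the starting material charged; "neither" if no more than 2 percentage points parts them (alder / maple / neither)
- how much ring is there at the end, in percent of the starting material charged: alder
- how much ring is there at the end, in percent of the starting material charged: maple



Take the even split, one part ring to one part starting material, as the zero of the scale, and call the split the fraction of the charge in ring over the fraction in starting material. The last readings give a split of 0.773 in theta at 55 °C and 0.986 in epsilon at 68 °C. Theta already reads 0.778 at 4.00 min, and alder and maple both run hotter and longer than that, so I treat the pair as under thermodynamic control in both.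

The heat gain, the factor by which the split grows from theta's temperature to epsilon's, reads 1.28. Raised to the temperature step, counted in that span, it gives a split of 0.849 for alder and 1.12 for maple.

At the last readings the pair held 53.9 % of the charge in theta and 56.4 % in epsilon. With their mean, 55.2 %, I expect 25.3 % ring in alder and 29.2 % in maple. That gap of 3.9 percentage points clears the margin, so I would charge maple. The pair share is the weak figure, because epsilon has both the larger charge and the higher temperature, and maple is more dilute than either.

The forecast also names maple, with 25 % for alder and 31 % for maple, more than my maple figure, and it reckons maple as “third pool about 43%, ratio about 1.14, ring about 31%”.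

The flasks give 22.3 % ring in alder and 36.8 % in maple, so maple wins.

    starting material ⇌ ring (K = 0.833, k = 0.0284 s⁻¹, Ea = 99.0 kJ mol⁻¹, ΔH = 20.0 kJ mol⁻¹)
    2 starting material ⇌ open dimer (K = 1.06 L mol⁻¹, k = 0.0488 L mol⁻¹ s⁻¹, Ea = 74.0 kJ mol⁻¹, ΔH = −46.0 kJ mol⁻¹)
    starting material ⇌ dormant form (K = 1.50, k = 0.00316 s⁻¹, Ea = 87.0 kJ mol⁻¹, ΔH = −35.0 kJ mol⁻¹)
    (constants at 60 °C)

Moving theta to maple's temperature with its charge and time held brings ring to 36.5 %, while moving its charge to maple's with its temperature and time held leaves ring at 22.9 %. Maple ends with a split of 1.14, where the heat gain gave 1.12. For a flask like maple kept at 100 °C, the heat gain gives 1.79, and that flask holds 56.1 % ring over 31.0 % starting material, a split of 1.81.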